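**Assumption:** the target is the trans-2-aryl-3-hydroxymethyl-2,3-dihydrobenzofuran with (2S,3R) configuration, which I derived from the SMILES. The chiral porphyrin enantiomer that gives the (2S,3S) ester 13 will be chosen by a short screen of the two antipodes.

## Retrosynthesis
- The target comes from global deprotection of the tert-butyl cinnamate and the aryl TIPS ether, after chemoselective LiBH4 reduction of the C3 methyl ester to CH2OH.
- The dihydrobenzofuran ring is made in one step by asymmetric Co(II)-metalloradical 1,5-C–H alkylation of an o-(benzyloxy)aryl diazoacetate. This forms the C2–C3 bond and sets both stereocenters, trans (new key step).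
- The diazoester comes from diazo transfer onto a methyl arylacetate. The arylacetate comes from Pd-catalysed Reformatsky (Negishi) coupling of an aryl iodide, which is made from 5-iodovanillin by O-benzylation (Mitsunobu) and an E-selective HWE reaction.
- Ring formation is therefore the only ring-forming event. The cinnamate is installed before it, and the two esters are differentiated as methyl (reduced) and tert-butyl (retained).

## Route

**Step 1**
Reactants: 1 vanillin (4-hydroxy-3-methoxybenzaldehyde); 2 triisopropylsilyl chloride
Product: 3 3-methoxy-4-(triisopropylsilyloxy)benzaldehyde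
Conditions: 2, imidazole, DMF, rt
Reagents that add atoms: TIPSCl, CC(C)[Si](Cl)(C(C)C)C(C)C
Why: Standard silylation of the phenol. It masks the phenol O–H, which would quench the Co-carbene radical, and the TIPS ether survives the later base, Zn, Pd and borohydride steps.

**Step 2**
Reactants: 3
Product: 4 (3-methoxy-4-(triisopropylsilyloxy)phenyl)methanol
Conditions: NaBH4, MeOH/THF, 0 °C → rt
Reagents that add atoms: none
Why: Chemoselective aldehyde reduction (hydride reduction). The aryl silyl ether is stable to NaBH4.

**Step 3**
Reactants: 5 5-iodovanillin (4-hydroxy-3-iodo-5-methoxybenzaldehyde); 4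
Product: 6 3-iodo-5-methoxy-4-[(3-methoxy-4-TIPSO-benzyl)oxy]benzaldehyde
Conditions: PPh3, DIAD, THF, 0 °C → rt
Reagents that add atoms: none (the benzylic alcohol 4 is the coupling partner)
Why: Mitsunobu O-alkylation. The phenol is acidic (pKa about 7, from the para CHO and ortho I), so it is a good pronucleophile. It builds the o-benzyl ether that will supply the C2–H and the C2 aryl group.

**Step 4**
Reactants: 6; 7 tert-butyl diethylphosphonoacetate
Product: 8 tert-butyl (E)-3-[3-iodo-5-methoxy-4-((3-methoxy-4-TIPSO-benzyl)oxy)phenyl]acrylate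
Conditions: 7, NaH, THF, 0 °C → rt
Reagents that add atoms: 7, CCOP(=O)(OCC)CC(=O)OC(C)(C)C
Why: Horner–Wadsworth–Emmons olefination gives the E-cinnamate (>20:1). The tert-butyl ester is orthogonal to the later LiBH4 reduction, and the aryl iodide is untouched.

**Step 5**
Reactants: 8; 9 methyl bromoacetate
Product: 10 tert-butyl (E)-3-[3-(2-methoxy-2-oxoethyl)-5-methoxy-4-((3-methoxy-4-TIPSO-benzyl)oxy)phenyl]acrylate
Conditions: 9, Zn dust, TMSCl (activation), THF, rt → BrZnCH2CO2Me; then 8, Pd2(dba)3 (2.5 mol%), Q-Phos (5 mol%), THF, 50 °C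
Reagents that add atoms: methyl bromoacetate, COC(=O)CBr
Why: Pd-catalysed Negishi/Reformatsky α-arylation of a zinc ester enolate. It tolerates the cinnamate, the silyl ether and the ortho-alkoxy group.

**Step 6**
Reactants: 10; 11 p-acetamidobenzenesulfonyl azide (p-ABSA)
Product: 12 tert-butyl (E)-3-[3-(1-diazo-2-methoxy-2-oxoethyl)-5-methoxy-4-((3-methoxy-4-TIPSO-benzyl)oxy)phenyl]acrylate
Conditions: 11, DBU, MeCN, rt
Reagents that add atoms: p-ABSA, CC(=O)Nc1ccc(cc1)S(=O)(=O)N=[N+]=[N-] (transfers N2)
Why: Regitz-type diazo transfer to the acidic benzylic CH2 of the arylacetate gives a bench-stable donor/acceptor diazo ester.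

**Step 7**
Reactants: 12
Product: 13 tert-butyl (E)-3-[(2S,3S)-3-(methoxycarbonyl)-7-methoxy-2-(3-methoxy-4-TIPSO-phenyl)-2,3-dihydrobenzofuran-5-yl]acrylate
Conditions: [Co(P*)] (D2-symmetric chiral amidoporphyrin Co(II), 5 mol%), PhMe (0.02 M), 4 Å MS, 40 °C, N2, 24 h
Reagents that add atoms: none (N2 is lost)
Why: Proposed new method: a chiral Co(II) porphyrin reacts with the aryldiazoacetate to give a Co(III)-carbene radical. This abstracts the weak, electron-rich α-oxy benzylic H from O–CH2Ar by 1,5-HAT. The resulting benzylic radical and the Co(III)-bound alkyl then close the five-membered ring by radical substitution, forming C2–C3. Both centres are fixed in the chiral pocket during this closure, and the sterically preferred trans arrangement is formed. The closest known reactions are Co(II)-metalloradical 1,5-C–H alkylation and Rh(II) donor/acceptor carbene C–H insertion. I am extending them to asymmetric construction of 2-aryl-2,3-dihydrobenzofuran-3-carboxylates from O-benzyl aryldiazoacetates. The cinnamate and aryl silyl ether are spectators, because the intramolecular HAT is much faster than intermolecular cyclopropanation of a tert-butyl cinnamate.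

**Step 8**
Reactants: 13
Product: 14 tert-butyl (E)-3-[(2S,3R)-3-(hydroxymethyl)-7-methoxy-2-(3-methoxy-4-TIPSO-phenyl)-2,3-dihydrobenzofuran-5-yl]acrylate
Conditions: LiBH4, THF, 0 °C → rt, 3 h (neutral workup)
Reagents that add atoms: none
Why: LiBH4 reduces the aliphatic methyl ester much faster than the tert-butyl cinnamate, and it does not touch the silyl ether. Both stereocenters are untouched; the C3 descriptor changes from S to R only because CIP priorities change (CH2OH versus CO2Me).

**Step 9**
Reactants: 14
Product: 15 (E)-3-[(2S,3R)-3-(hydroxymethyl)-7-methoxy-2-(3-methoxy-4-TIPSO-phenyl)-2,3-dihydrobenzofuran-5-yl]acrylic acid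
Conditions: TFA/CH2Cl2 (1:4), 0 °C → rt, 2 h
Reagents that add atoms: none (the tert-butyl group is lost as isobutylene)
Why: Acidolysis of the tert-butyl ester. The aryl TIPS ether and the dihydrobenzofuran survive these short, cold conditions.

**Step 10**
Reactants: 15
Product: 16 target, (E)-3-[(2S,3R)-2-(4-hydroxy-3-methoxyphenyl)-3-(hydroxymethyl)-7-methoxy-2,3-dihydrobenzofuran-5-yl]acrylic acid
Conditions: TBAF, AcOH (1 equiv), THF, 0 °C, 15 min; then aqueous KHSO4 to pH 4
Reagents that add atoms: none (H from workup)
Why: Fluoride-mediated desilylation of the aryl silyl ether. The buffered conditions leave the cinnamate and the stereocenters intact.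

## Compound list
1 | vanillin | COc1cc(C=O)ccc1O | starting material
2 | triisopropylsilyl chloride | CC(C)[Si](Cl)(C(C)C)C(C)C | starting material
3 | 3-methoxy-4-(TIPSO)benzaldehyde | COc1cc(C=O)ccc1O[Si](C(C)C)(C(C)C)C(C)C | intermediate
4 | (3-methoxy-4-TIPSO-phenyl)methanol | COc1cc(CO)ccc1O[Si](C(C)C)(C(C)C)C(C)C | intermediate
5 | 5-iodovanillin | COc1cc(C=O)cc(I)c1O | starting material
6 | 3-iodo-5-methoxy-4-[(3-methoxy-4-TIPSO-benzyl)oxy]benzaldehyde | COc1cc(C=O)cc(I)c1OCc1ccc(O[Si](C(C)C)(C(C)C)C(C)C)c(OC)c1 | intermediate
7 | tert-butyl diethylphosphonoacetate | CCOP(=O)(OCC)CC(=O)OC(C)(C)C | starting material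
8 | tert-butyl (E)-cinnamate aryl iodide | COc1cc(/C=C/C(=O)OC(C)(C)C)cc(I)c1OCc1ccc(O[Si](C(C)C)(C(C)C)C(C)C)c(OC)c1 | intermediate
9 | methyl bromoacetate | COC(=O)CBr | starting material
10 | methyl arylacetate | COc1cc(/C=C/C(=O)OC(C)(C)C)cc(CC(=O)OC)c1OCc1ccc(O[Si](C(C)C)(C(C)C)C(C)C)c(OC)c1 | intermediate
11 | p-ABSA | CC(=O)Nc1ccc(cc1)S(=O)(=O)N=[N+]=[N-] | starting material
12 | aryl diazoacetate | COc1cc(/C=C/C(=O)OC(C)(C)C)cc(C(=[N+]=[N-])C(=O)OC)c1OCc1ccc(O[Si](C(C)C)(C(C)C)C(C)C)c(OC)c1 | intermediate
13 | (2S,3S)-trans dihydrobenzofuran methyl ester | COc1cc([C@H]2Oc3c(OC)cc(/C=C/C(=O)OC(C)(C)C)cc3[C@@H]2C(=O)OC)ccc1O[Si](C(C)C)(C(C)C)C(C)C | intermediate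
14 | (2S,3R) primary alcohol, tert-butyl ester, TIPS ether | COc1cc([C@H]2Oc3c(OC)cc(/C=C/C(=O)OC(C)(C)C)cc3[C@@H]2CO)ccc1O[Si](C(C)C)(C(C)C)C(C)C | intermediate
15 | (2S,3R) acid, TIPS ether | COc1cc([C@H]2Oc3c(OC)cc(/C=C/C(=O)O)cc3[C@@H]2CO)ccc1O[Si](C(C)C)(C(C)C)C(C)C | intermediate
16 | target | COc1cc([C@H]2Oc3c(OC)cc(/C=C/C(=O)O)cc3[C@@H]2CO)ccc1O | target

## Totals
- Total steps: 10.
- Longest linear sequence: 10 steps (vanillin to target); it is 8 steps from 5-iodovanillin.

## Three steps most likely to fail
1. **Step 7 (new Co-metalloradical C–H alkylation).** Donor/acceptor diazoesters are sluggish with Co(II), and the ee and trans selectivity are unproven.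
   - Fallback: run the insertion with achiral Rh2(OAc)4, which is known to give trans-2-aryl-dihydrobenzofuran-3-carboxylates as the racemate. Carry that through step 8, then resolve alcohol 14 by Pseudomonas cepacia lipase acylation (vinyl acetate) or preparative chiral SFC.
2. **Step 5 (Negishi α-arylation).** The hindered, electron-rich aryl iodide could give Heck side reactions with the cinnamate or poor conversion.
   - Fallback: Cu-catalysed malonate arylation of 8 (CuI, 2-phenylphenol, Cs2CO3, diethyl malonate), followed by Krapcho decarboxylation. This gives the ethyl arylacetate, and the later steps are unchanged.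
3. **Step 9 (TFA deprotection).** The electron-rich benzylic C2–O bond may ionise or open under acid, which would erode ee.
   - Fallback: re-sequence so the cinnamic acid is built last under basic conditions. Carry the aldehyde as a dimethyl acetal instead of the tert-butyl cinnamate, do the steps through the LiBH4 reduction, then remove the acetal, and finish with Knoevenagel–Doebner condensation (malonic acid, pyridine/piperidine) and TBAF.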